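**Retrosynthetic overview**

1. The target is a ring-opened epigallocatechin gallate (upper unit, a 1,1,3-triarylpropan-2-yl gallate) joined through its diarylmethine carbon to C6 of an intact epigallocatechin gallate (lower unit). The 17 phenols are carried as benzyl ethers and both gallates are put on in one late double esterification.
2. Key disconnection: pyran ring C of the lower flavan is opened at O1–C8a and at C2–aryl, giving an α-alkoxy aldehyde on a fluoroarene and an aryl Grignard reagent. In the forward sense one pot sets C2 by chelation-controlled addition and closes ring C by displacing fluoride at C8a with retention at C2, which gives the 2,3-cis series directly.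
3. Enabling feature: in ring A, C8a lies para to C6 (the carbon bearing the upper unit) and meta to the C5 and C7 oxygens. A 2,6-dioxygenated 4-fluorophenyl group is therefore symmetric about the C6–C8a axis, its two C–H positions (C4a/C8) are equivalent, and fluorine first directs metalation to them and then leaves for O1.
4. Upper half: the C2(upper)–C6 bond comes from inversion opening of a Shi epoxide of an (E)-1,3-diarylpropene at its benzylic carbon by the 2,6-bis(benzyloxy)-4-fluorophenyl magnesium/copper reagent; the C4a–C4 bond comes from fluorine-directed lithiation and opening of methyl (R)-glycidate.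
5. Ring order: all benzene rings are bought as arenes; the only ring formed is pyran ring C, closed in the key step.

Key step: step 13

Assumption: the arenes, methyl (R)-glycidate and the D-fructose-derived Shi ketone used as starting materials are taken as purchasable, and metalation of the 3,5-bis(benzyloxy)fluoroarene is taken to occur at the C–H between F and OBn, as in simpler 3-alkoxyfluoroarenes.

**Route**

Step 1
Reactants: 1 3,4,5-tris(benzyloxy)benzaldehyde
Product: 2 ethyl (E)-3-[3,4,5-tris(benzyloxy)phenyl]prop-2-enoate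
Conditions: triethyl phosphonoacetate, NaH, THF, 0 °C to rt
Reagents that add atoms: triethyl phosphonoacetate, CCOC(=O)CP(=O)(OCC)OCC
Why: Horner–Wadsworth–Emmons olefination with a stabilised phosphonate should give the (E)-cinnamate.

Step 2
Reactants: 2 ethyl (E)-3-[3,4,5-tris(benzyloxy)phenyl]prop-2-enoate
Product: 3 (E)-3-[3,4,5-tris(benzyloxy)phenyl]prop-2-en-1-ol
Conditions: i-Bu2AlH (2.2 equiv), CH2Cl2, −78 °C; aq. potassium sodium tartrate work-up
Reagents that add atoms: none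
Why: 1,2-reduction of the enoate by the aluminium hydride should give the allylic alcohol without touching the alkene or the benzyl ethers.

Step 3
Reactants: 3 (E)-3-[3,4,5-tris(benzyloxy)phenyl]prop-2-en-1-ol; 4 1,3,5-tris(benzyloxy)benzene (3 equiv)
Product: 5 1,3,5-tris(benzyloxy)-2-[(E)-3-[3,4,5-tris(benzyloxy)phenyl]prop-2-en-1-yl]benzene
Conditions: H2SO4/SiO2 (cat.), CH2Cl2, rt
Reagents that add atoms: none
Why: Friedel–Crafts allylation with loss of water, in which the aryl-stabilised cinnamyl cation is attacked at its terminus remote from the aryl group by the threefold-symmetric arene (no regiochemical choice), should give the conjugated (E)-1,3-diarylpropene, the excess of 4 limiting double alkylation.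

Step 4
Reactants: 5 1,3,5-tris(benzyloxy)-2-[(E)-3-[3,4,5-tris(benzyloxy)phenyl]prop-2-en-1-yl]benzene
Product: 6 (2R,3R)-2-[3,4,5-tris(benzyloxy)phenyl]-3-[2,4,6-tris(benzyloxy)benzyl]oxirane
Conditions: D-fructose-derived Shi ketone (1,2:4,5-di-O-isopropylidene-β-D-erythro-2,3-hexodiulo-2,6-pyranose, 30 mol %), Oxone (2KHSO5·KHSO4·K2SO4), K2CO3, Bu4NHSO4, MeCN/dimethoxymethane/aq. Na2B4O7 buffer, 0 °C
Reagents that add atoms: potassium peroxymonosulfate (active component of Oxone), OOS(=O)(=O)[O-].[K+]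
Why: Shi asymmetric epoxidation (chiral dioxirane, spiro transition state) is at its best with trans-disubstituted styrenes, and the D-fructose-derived ketone should deliver oxygen to the face that gives the (R,R)-trans-epoxide.

Step 5
Reactants: 7 1,3,5-trifluoro-2-nitrobenzene
Product: 8 1,3-bis(benzyloxy)-5-fluoro-2-nitrobenzene
Conditions: BnOH (2.1 equiv), KOt-Bu (2.1 equiv), toluene, −20 °C to rt
Reagents that add atoms: benzyl alcohol, OCc1ccccc1
Why: Nucleophilic aromatic substitution of ortho/para-fluoronitroarenes by alkoxides in a non-polar solvent is ortho-selective (potassium bridging between the nitro oxygen and the alkoxide), so both ortho fluorines should be exchanged while the para fluorine is kept.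

Step 6
Reactants: 8 1,3-bis(benzyloxy)-5-fluoro-2-nitrobenzene
Product: 9 2,6-bis(benzyloxy)-4-fluoroaniline
Conditions: H2 (1 atm), 5% Pt/C (sulfided), EtOAc, rt
Reagents that add atoms: none
Why: Chemoselective catalytic hydrogenation of the nitro group over sulfided platinum should leave the aryl benzyl ethers and the C–F bond intact.

Step 7
Reactants: 9 2,6-bis(benzyloxy)-4-fluoroaniline
Product: 11 1,3-bis(benzyloxy)-5-fluoro-2-iodobenzene, via diazonium tosylate 10 (not isolated)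
Conditions: p-TsOH·H2O, NaNO2, KI, MeCN/H2O, 10 °C to rt
Reagents that add atoms: potassium iodide, [K+].[I-]
Why: Diazotisation followed by Sandmeyer-type iodide substitution (no copper needed for iodide) should put the halogen exactly at the carbon flanked by the two benzyloxy groups.

Step 8
Reactants: 11 1,3-bis(benzyloxy)-5-fluoro-2-iodobenzene; 6 (2R,3R)-2-[3,4,5-tris(benzyloxy)phenyl]-3-[2,4,6-tris(benzyloxy)benzyl]oxirane
Product: 13 (1R,2R)-1-[2,6-bis(benzyloxy)-4-fluorophenyl]-1-[3,4,5-tris(benzyloxy)phenyl]-3-[2,4,6-tris(benzyloxy)phenyl]propan-2-ol, via arylmagnesium chloride 12 (not isolated)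
Conditions: i-PrMgCl·LiCl, THF, −15 to 0 °C; then CuI (15 mol %), 6, −30 to 0 °C; aq. NH4Cl
Reagents that add atoms: none
Why: Iodine–magnesium exchange followed by copper-catalysed SN2 opening of the aryl epoxide at its benzylic carbon with inversion should set the diarylmethine centre as R from the (R,R)-epoxide, while the carbinol centre is carried over unchanged (anti relationship).

Step 9
Reactants: 13 (1R,2R)-1-[2,6-bis(benzyloxy)-4-fluorophenyl]-1-[3,4,5-tris(benzyloxy)phenyl]-3-[2,4,6-tris(benzyloxy)phenyl]propan-2-ol; 14 methyl (2R)-oxirane-2-carboxylate (methyl (R)-glycidate)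
Product: 17 methyl (2R)-3-[2,4-bis(benzyloxy)-6-fluoro-3-[(1R,2R)-2-hydroxy-1-[3,4,5-tris(benzyloxy)phenyl]-3-[2,4,6-tris(benzyloxy)phenyl]propyl]phenyl]-2-hydroxypropanoate, via dilithio species 15 (not isolated), via bis(bromomagnesium) species 16 (not isolated)
Conditions: n-BuLi (2.2 equiv), THF, −78 °C; MgBr2·OEt2 (2.5 equiv), −78 to −40 °C; CuI (10 mol %), 14, −40 to −20 °C; aq. NH4Cl
Reagents that add atoms: none
Why: After O-deprotonation, fluorine-directed ortho-lithiation should take place at the ring-A C–H flanked by F and OBn (its two copies are equivalent by the local symmetry of the ring), and the derived aryl magnesium/copper species should open the glycidate at its CH2 terminus (SN2), so that the C3 stereocentre is taken unchanged from 14.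

Step 10
Reactants: 17 methyl (2R)-3-[2,4-bis(benzyloxy)-6-fluoro-3-[(1R,2R)-2-hydroxy-1-[3,4,5-tris(benzyloxy)phenyl]-3-[2,4,6-tris(benzyloxy)phenyl]propyl]phenyl]-2-hydroxypropanoate
Product: 18 methyl (2R)-3-[2,4-bis(benzyloxy)-6-fluoro-3-[(1R,2R)-2-(methoxymethoxy)-1-[3,4,5-tris(benzyloxy)phenyl]-3-[2,4,6-tris(benzyloxy)phenyl]propyl]phenyl]-2-(methoxymethoxy)propanoate
Conditions: MOMCl, i-Pr2NEt, Bu4NI (cat.), CH2Cl2, 0 °C to reflux
Reagents that add atoms: chloromethyl methyl ether, COCCl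
Why: Alkylation of both secondary hydroxyls gives base-stable acetal ethers, and the α-OMOM group of the ester is the chelating group needed later.

Step 11
Reactants: 18 methyl (2R)-3-[2,4-bis(benzyloxy)-6-fluoro-3-[(1R,2R)-2-(methoxymethoxy)-1-[3,4,5-tris(benzyloxy)phenyl]-3-[2,4,6-tris(benzyloxy)phenyl]propyl]phenyl]-2-(methoxymethoxy)propanoate
Product: 19 (2R)-3-[2,4-bis(benzyloxy)-6-fluoro-3-[(1R,2R)-2-(methoxymethoxy)-1-[3,4,5-tris(benzyloxy)phenyl]-3-[2,4,6-tris(benzyloxy)phenyl]propyl]phenyl]-2-(methoxymethoxy)propanal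
Conditions: i-Bu2AlH (1.1 equiv), CH2Cl2, −78 °C; MeOH then aq. potassium sodium tartrate at −78 °C; used at once
Reagents that add atoms: none
Why: Partial reduction of an α-alkoxy ester by DIBAL-H stops at the aldehyde because the chelated tetrahedral aluminium intermediate survives at −78 °C, and the cold, neutral work-up should keep the α-centre intact.

Step 12
Reactants: 20 5-bromobenzene-1,2,3-triol
Product: 21 1,2,3-tris(benzyloxy)-5-bromobenzene
Conditions: BnBr, K2CO3, DMF, 60 °C, under N2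
Reagents that add atoms: benzyl bromide, BrCc1ccccc1
Why: Williamson etherification of the three phenols gives the ring-B bromide in the same protecting-group pattern as the other fragments.

Step 13
Reactants: 19 (2R)-3-[2,4-bis(benzyloxy)-6-fluoro-3-[(1R,2R)-2-(methoxymethoxy)-1-[3,4,5-tris(benzyloxy)phenyl]-3-[2,4,6-tris(benzyloxy)phenyl]propyl]phenyl]-2-(methoxymethoxy)propanal; 21 1,2,3-tris(benzyloxy)-5-bromobenzene
Product: 24 (2R,3R)-5,7-bis(benzyloxy)-3-(methoxymethoxy)-6-[(1R,2R)-2-(methoxymethoxy)-1-[3,4,5-tris(benzyloxy)phenyl]-3-[2,4,6-tris(benzyloxy)phenyl]propyl]-2-[3,4,5-tris(benzyloxy)phenyl]chromane, via arylmagnesium bromide 22 (not isolated), via bromomagnesium alkoxide 23 (not isolated)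
Conditions: 21, Mg, THF, 40 °C; then 19, MgBr2·OEt2, CH2Cl2/THF, −78 °C; then KOt-Bu (3 equiv), DMPU, 60 °C
Reagents that add atoms: none
Why: The aryl Grignard reagent 22 adds to the magnesium chelate between the aldehyde oxygen and the α-OMOM oxygen of 19 (Cram chelate, attack anti to the benzylic CH2 group), which should set C2 as R, syn to the R centre at C3 that came from the glycidate. Exchange of the counter-ion with KOt-Bu in DMPU frees the alkoxide of 23, whose oxygen (O1) adds to the fluorine-bearing ring carbon C8a and expels fluoride through a Meisenheimer-type intermediate; the closest known reaction type is the intramolecular SNAr etherification of non-activated 3,5-dialkoxyfluoroarenes by secondary alkoxides to give chromans and flavans. Ring C closes in a 6-exo-trig mode (attack on an sp2 ring carbon, the displaced π bond lying outside the new ring). No bond to C2 or C3 is touched in the closure, so the syn carbinol is carried with retention into the 2,3-cis (2R,3R) flavan, without the oxidation/reduction correction that an O1–C2 closure with inversion would require. Site selectivity is fixed by the substrate: fluorine is the only leaving group on ring A and sits ortho to the tether, the C5 and C7 benzyloxy groups are meta to it and do not deactivate the ipso carbon by resonance, and only the C2 oxygen is free because the C3 and upper oxygens are MOM ethers. In one operation the step brings in ring B, creates the C2 stereocentre, and forms the C2–aryl and O1–C8a bonds and the only ring made in the synthesis.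

Step 14
Reactants: 24 (2R,3R)-5,7-bis(benzyloxy)-3-(methoxymethoxy)-6-[(1R,2R)-2-(methoxymethoxy)-1-[3,4,5-tris(benzyloxy)phenyl]-3-[2,4,6-tris(benzyloxy)phenyl]propyl]-2-[3,4,5-tris(benzyloxy)phenyl]chromane
Product: 25 (2R,3R)-5,7-bis(benzyloxy)-6-[(1R,2R)-2-hydroxy-1-[3,4,5-tris(benzyloxy)phenyl]-3-[2,4,6-tris(benzyloxy)phenyl]propyl]-2-[3,4,5-tris(benzyloxy)phenyl]chroman-3-ol
Conditions: ZnBr2, n-PrSH, CH2Cl2, 0 °C
Reagents that add atoms: none
Why: Lewis-acid activation of the acetal and capture of the methoxymethyl cation by the thiol should remove both MOM groups under conditions too mild to cleave aryl benzyl ethers or ionise the flavan C2–O bond.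

Step 15
Reactants: 25 (2R,3R)-5,7-bis(benzyloxy)-6-[(1R,2R)-2-hydroxy-1-[3,4,5-tris(benzyloxy)phenyl]-3-[2,4,6-tris(benzyloxy)phenyl]propyl]-2-[3,4,5-tris(benzyloxy)phenyl]chroman-3-ol; 26 3,4,5-tris(benzyloxy)benzoic acid (3 equiv)
Product: 27 heptadeca-O-benzyl derivative of the target: (2R,3R)-5,7-bis(benzyloxy)-6-[(1R,2R)-2-[3,4,5-tris(benzyloxy)benzoyloxy]-1-[3,4,5-tris(benzyloxy)phenyl]-3-[2,4,6-tris(benzyloxy)phenyl]propyl]-2-[3,4,5-tris(benzyloxy)phenyl]chroman-3-yl 3,4,5-tris(benzyloxy)benzoate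
Conditions: DCC, DMAP, CH2Cl2, rt to 35 °C
Reagents that add atoms: none
Why: Steglich esterification acylates both remaining secondary hydroxyls with the same protected galloyl group in one step, as is standard for flavan-3-ol gallates.

Step 16
Reactants: 27 heptadeca-O-benzyl derivative of the target
Product: 28 CNP0240551.1 (target)
Conditions: H2 (1 atm), Pd(OH)2/C, THF/MeOH, rt; filtration and Sephadex LH-20 under argon
Reagents that add atoms: none
Why: Global hydrogenolysis of the 17 aryl benzyl ethers over Pd(OH)2/C should leave the gallate esters, the flavan C2–O bond and all four stereocentres untouched.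

**Compound list**

1 | 3,4,5-tris(benzyloxy)benzaldehyde | O=Cc1cc(OCc2ccccc2)c(OCc2ccccc2)c(OCc2ccccc2)c1 | starting material
2 | ethyl (E)-3-[3,4,5-tris(benzyloxy)phenyl]prop-2-enoate | CCOC(=O)/C=C/c1cc(OCc2ccccc2)c(OCc2ccccc2)c(OCc2ccccc2)c1 | intermediate
3 | (E)-3-[3,4,5-tris(benzyloxy)phenyl]prop-2-en-1-ol | OC/C=C/c1cc(OCc2ccccc2)c(OCc2ccccc2)c(OCc2ccccc2)c1 | intermediate
4 | 1,3,5-tris(benzyloxy)benzene | c1c(OCc2ccccc2)cc(OCc2ccccc2)cc1OCc1ccccc1 | starting material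
5 | 1,3,5-tris(benzyloxy)-2-[(E)-3-[3,4,5-tris(benzyloxy)phenyl]prop-2-en-1-yl]benzene | C(/C=C/c1cc(OCc2ccccc2)c(OCc2ccccc2)c(OCc2ccccc2)c1)c1c(OCc2ccccc2)cc(OCc2ccccc2)cc1OCc1ccccc1 | intermediate
6 | (2R,3R)-2-[3,4,5-tris(benzyloxy)phenyl]-3-[2,4,6-tris(benzyloxy)benzyl]oxirane | C(c1c(OCc2ccccc2)cc(OCc2ccccc2)cc1OCc1ccccc1)[C@H]1O[C@@H]1c1cc(OCc2ccccc2)c(OCc2ccccc2)c(OCc2ccccc2)c1 | intermediate
7 | 1,3,5-trifluoro-2-nitrobenzene | [O-][N+](=O)c1c(F)cc(F)cc1F | starting material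
8 | 1,3-bis(benzyloxy)-5-fluoro-2-nitrobenzene | [O-][N+](=O)c1c(OCc2ccccc2)cc(F)cc1OCc1ccccc1 | intermediate
9 | 2,6-bis(benzyloxy)-4-fluoroaniline | Nc1c(OCc2ccccc2)cc(F)cc1OCc1ccccc1 | intermediate
10 | 2,6-bis(benzyloxy)-4-fluorobenzenediazonium 4-methylbenzenesulfonate | Cc1ccc(cc1)S(=O)(=O)[O-].N#[N+]c1c(OCc2ccccc2)cc(F)cc1OCc1ccccc1 | intermediate
11 | 1,3-bis(benzyloxy)-5-fluoro-2-iodobenzene | Ic1c(OCc2ccccc2)cc(F)cc1OCc1ccccc1 | intermediate
12 | [2,6-bis(benzyloxy)-4-fluorophenyl]magnesium chloride | Cl[Mg]c1c(OCc2ccccc2)cc(F)cc1OCc1ccccc1 | intermediate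
13 | (1R,2R)-1-[2,6-bis(benzyloxy)-4-fluorophenyl]-1-[3,4,5-tris(benzyloxy)phenyl]-3-[2,4,6-tris(benzyloxy)phenyl]propan-2-ol | O[C@H](Cc1c(OCc2ccccc2)cc(OCc2ccccc2)cc1OCc1ccccc1)[C@H](c1cc(OCc2ccccc2)c(OCc2ccccc2)c(OCc2ccccc2)c1)c1c(OCc2ccccc2)cc(F)cc1OCc1ccccc1 | intermediate
14 | methyl (2R)-oxirane-2-carboxylate | COC(=O)[C@H]1CO1 | starting material
15 | O,C-dilithio derivative of 13 (lithium alkoxide; aryllithium at the ring carbon between F and OBn) | [Li]O[C@H](Cc1c(OCc2ccccc2)cc(OCc2ccccc2)cc1OCc1ccccc1)[C@H](c1cc(OCc2ccccc2)c(OCc2ccccc2)c(OCc2ccccc2)c1)c1c(OCc2ccccc2)c([Li])c(F)cc1OCc1ccccc1 | intermediate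
16 | O,C-bis(bromomagnesium) derivative of 13 (same positions as in 15) | Br[Mg]O[C@H](Cc1c(OCc2ccccc2)cc(OCc2ccccc2)cc1OCc1ccccc1)[C@H](c1cc(OCc2ccccc2)c(OCc2ccccc2)c(OCc2ccccc2)c1)c1c(OCc2ccccc2)c([Mg]Br)c(F)cc1OCc1ccccc1 | intermediate
17 | methyl (2R)-3-[2,4-bis(benzyloxy)-6-fluoro-3-[(1R,2R)-2-hydroxy-1-[3,4,5-tris(benzyloxy)phenyl]-3-[2,4,6-tris(benzyloxy)phenyl]propyl]phenyl]-2-hydroxypropanoate | O[C@H](Cc1c(OCc2ccccc2)cc(OCc2ccccc2)cc1OCc1ccccc1)[C@H](c1cc(OCc2ccccc2)c(OCc2ccccc2)c(OCc2ccccc2)c1)c1c(OCc2ccccc2)c(C[C@@H](O)C(=O)OC)c(F)cc1OCc1ccccc1 | intermediate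
18 | methyl (2R)-3-[2,4-bis(benzyloxy)-6-fluoro-3-[(1R,2R)-2-(methoxymethoxy)-1-[3,4,5-tris(benzyloxy)phenyl]-3-[2,4,6-tris(benzyloxy)phenyl]propyl]phenyl]-2-(methoxymethoxy)propanoate | COCO[C@H](Cc1c(OCc2ccccc2)cc(OCc2ccccc2)cc1OCc1ccccc1)[C@H](c1cc(OCc2ccccc2)c(OCc2ccccc2)c(OCc2ccccc2)c1)c1c(OCc2ccccc2)c(C[C@@H](OCOC)C(=O)OC)c(F)cc1OCc1ccccc1 | intermediate
19 | (2R)-3-[2,4-bis(benzyloxy)-6-fluoro-3-[(1R,2R)-2-(methoxymethoxy)-1-[3,4,5-tris(benzyloxy)phenyl]-3-[2,4,6-tris(benzyloxy)phenyl]propyl]phenyl]-2-(methoxymethoxy)propanal | COCO[C@H](Cc1c(OCc2ccccc2)cc(OCc2ccccc2)cc1OCc1ccccc1)[C@H](c1cc(OCc2ccccc2)c(OCc2ccccc2)c(OCc2ccccc2)c1)c1c(OCc2ccccc2)c(C[C@@H](OCOC)C=O)c(F)cc1OCc1ccccc1 | intermediate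
20 | 5-bromobenzene-1,2,3-triol | Oc1cc(Br)cc(O)c1O | starting material
21 | 1,2,3-tris(benzyloxy)-5-bromobenzene | Brc1cc(OCc2ccccc2)c(OCc2ccccc2)c(OCc2ccccc2)c1 | intermediate
22 | [3,4,5-tris(benzyloxy)phenyl]magnesium bromide | Br[Mg]c1cc(OCc2ccccc2)c(OCc2ccccc2)c(OCc2ccccc2)c1 | intermediate
23 | bromomagnesium (1R,2R)-3-[2,4-bis(benzyloxy)-6-fluoro-3-[(1R,2R)-2-(methoxymethoxy)-1-[3,4,5-tris(benzyloxy)phenyl]-3-[2,4,6-tris(benzyloxy)phenyl]propyl]phenyl]-2-(methoxymethoxy)-1-[3,4,5-tris(benzyloxy)phenyl]propan-1-olate | COCO[C@H](Cc1c(OCc2ccccc2)cc(OCc2ccccc2)cc1OCc1ccccc1)[C@H](c1cc(OCc2ccccc2)c(OCc2ccccc2)c(OCc2ccccc2)c1)c1c(OCc2ccccc2)c(C[C@@H](OCOC)[C@@H](c2cc(OCc3ccccc3)c(OCc3ccccc3)c(OCc3ccccc3)c2)O[Mg]Br)c(F)cc1OCc1ccccc1 | intermediate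
24 | (2R,3R)-5,7-bis(benzyloxy)-3-(methoxymethoxy)-6-[(1R,2R)-2-(methoxymethoxy)-1-[3,4,5-tris(benzyloxy)phenyl]-3-[2,4,6-tris(benzyloxy)phenyl]propyl]-2-[3,4,5-tris(benzyloxy)phenyl]chromane | COCO[C@H](Cc1c(OCc2ccccc2)cc(OCc2ccccc2)cc1OCc1ccccc1)[C@H](c1cc(OCc2ccccc2)c(OCc2ccccc2)c(OCc2ccccc2)c1)c1c(OCc3ccccc3)cc2c(c1OCc1ccccc1)C[C@@H](OCOC)[C@@H](c1cc(OCc3ccccc3)c(OCc3ccccc3)c(OCc3ccccc3)c1)O2 | intermediate
25 | (2R,3R)-5,7-bis(benzyloxy)-6-[(1R,2R)-2-hydroxy-1-[3,4,5-tris(benzyloxy)phenyl]-3-[2,4,6-tris(benzyloxy)phenyl]propyl]-2-[3,4,5-tris(benzyloxy)phenyl]chroman-3-ol | O[C@H](Cc1c(OCc2ccccc2)cc(OCc2ccccc2)cc1OCc1ccccc1)[C@H](c1cc(OCc2ccccc2)c(OCc2ccccc2)c(OCc2ccccc2)c1)c1c(OCc3ccccc3)cc2c(c1OCc1ccccc1)C[C@@H](O)[C@@H](c1cc(OCc3ccccc3)c(OCc3ccccc3)c(OCc3ccccc3)c1)O2 | intermediate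
26 | 3,4,5-tris(benzyloxy)benzoic acid | OC(=O)c1cc(OCc2ccccc2)c(OCc2ccccc2)c(OCc2ccccc2)c1 | starting material
27 | heptadeca-O-benzyl derivative of the target (both C3 oxygens as 3,4,5-tris(benzyloxy)benzoates) | O=C(O[C@H](Cc1c(OCc2ccccc2)cc(OCc2ccccc2)cc1OCc1ccccc1)[C@H](c1cc(OCc2ccccc2)c(OCc2ccccc2)c(OCc2ccccc2)c1)c1c(OCc3ccccc3)cc2c(c1OCc1ccccc1)C[C@@H](OC(=O)c1cc(OCc3ccccc3)c(OCc3ccccc3)c(OCc3ccccc3)c1)[C@@H](c1cc(OCc3ccccc3)c(OCc3ccccc3)c(OCc3ccccc3)c1)O2)c1cc(OCc2ccccc2)c(OCc2ccccc2)c(OCc2ccccc2)c1 | intermediate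
28 | CNP0240551.1: (2R,3R)-5,7-dihydroxy-6-[(1R,2R)-2-(3,4,5-trihydroxybenzoyloxy)-1-(3,4,5-trihydroxyphenyl)-3-(2,4,6-trihydroxyphenyl)propyl]-2-(3,4,5-trihydroxyphenyl)chroman-3-yl 3,4,5-trihydroxybenzoate | O=C(O[C@H](Cc1c(O)cc(O)cc1O)[C@H](c1cc(O)c(O)c(O)c1)c1c(O)cc2c(c1O)C[C@@H](OC(=O)c1cc(O)c(O)c(O)c1)[C@@H](c1cc(O)c(O)c(O)c1)O2)c1cc(O)c(O)c(O)c1 | target

**Step count and risks**

Total step count: 16. Longest linear sequence: 12 steps (steps 1–4, 8–11 and 13–16).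

Steps most likely to fail:

Step 8. The hindered, doubly ortho-substituted aryl copper species may attack the non-benzylic epoxide carbon, the electron-rich epoxide may isomerise to a ketone under the Lewis-acidic magnesium salts, or stereospecificity may be partly lost through an open benzylic cation. The fallback sets out from 3 (with 12 and 4) and comes back at 13. Allylic alcohol 3 would be epoxidised under Sharpless conditions (Ti(OiPr)4, D-(−)-diethyl tartrate, t-BuOOH, 4 Å molecular sieves, CH2Cl2, −20 °C) to [(2R,3R)-3-[3,4,5-tris(benzyloxy)phenyl]oxiran-2-yl]methanol F1. Its free hydroxyl, as the magnesium alkoxide, steers the copper-catalysed attack of 12 (2.5 equiv, CuI, THF, −30 °C) to the benzylic C3 with inversion, giving (2S,3R)-3-[2,6-bis(benzyloxy)-4-fluorophenyl]-3-[3,4,5-tris(benzyloxy)phenyl]propane-1,2-diol F2. Selective sulfonylation of the primary hydroxyl (TsCl, Et3N, Bu2SnO cat., CH2Cl2) would give the monotosylate (2S,3R)-3-[2,6-bis(benzyloxy)-4-fluorophenyl]-2-hydroxy-3-[3,4,5-tris(benzyloxy)phenyl]propyl 4-methylbenzenesulfonate F3, and K2CO3 in MeOH would close it to (2S)-2-[(R)-[2,6-bis(benzyloxy)-4-fluorophenyl][3,4,5-tris(benzyloxy)phenyl]methyl]oxirane F4. Lithiation of 4 (n-BuLi, THF, 0 °C) gives [2,4,6-tris(benzyloxy)phenyl]lithium F5, which with BF3·OEt2 at −78 °C opens F4 at its CH2 terminus and returns to 13.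

Step 13. The aryl addition may leak through a non-chelated (Felkin–Anh) transition state, which after ring closure would give the 2,3-trans flavan, or fluoride displacement may stall while the alkoxide is still bound to magnesium. The fallback sets out from 19 (with 22) and comes back at 24; it sets C2 by hydride delivery instead of aryl delivery and closes the ring as a separate step. Addition of 22 to 19 in THF without a chelating additive would give the epimeric carbinols (2R)-3-[2,4-bis(benzyloxy)-6-fluoro-3-[(1R,2R)-2-(methoxymethoxy)-1-[3,4,5-tris(benzyloxy)phenyl]-3-[2,4,6-tris(benzyloxy)phenyl]propyl]phenyl]-2-(methoxymethoxy)-1-[3,4,5-tris(benzyloxy)phenyl]propan-1-ol (both C1 epimers) F6. Dess–Martin oxidation would converge them on the aryl ketone, the corresponding propan-1-one F7. Reduction with K[(s-Bu)3BH] in THF at −78 °C (Felkin–Anh control, hydride anti to the α-OMOM group) should give the syn alcohol, the (1R,2R)-propan-1-ol F8. KH and 18-crown-6 in THF/DMF (0 °C to rt) would then effect the fluoride displacement from the free potassium alkoxide to give 24.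

Step 9. The ortho-fluoroaryl metal may lose fluoride (aryne formation), or the ester of the glycidate may be attacked, during the slow lithium-to-magnesium-to-copper relay. The fallback sets out from 13 (through 15) and comes back at 19; it uses a Lewis-acid-promoted opening of an ether-protected epoxide by the aryllithium itself. Dilithio species 15 would be trapped at −78 °C with tert-butyldimethylsilyl (R)-glycidyl ether and BF3·OEt2 to give (1R,2R)-1-[2,6-bis(benzyloxy)-3-[(2R)-3-[(tert-butyldimethylsilyl)oxy]-2-hydroxypropyl]-4-fluorophenyl]-1-[3,4,5-tris(benzyloxy)phenyl]-3-[2,4,6-tris(benzyloxy)phenyl]propan-2-ol F9. MOMCl and i-Pr2NEt would give its bis(methoxymethyl) ether F10. Bu4NF in THF would free the primary alcohol (2R)-3-[2,4-bis(benzyloxy)-6-fluoro-3-[(1R,2R)-2-(methoxymethoxy)-1-[3,4,5-tris(benzyloxy)phenyl]-3-[2,4,6-tris(benzyloxy)phenyl]propyl]phenyl]-2-(methoxymethoxy)propan-1-ol F11, and Dess–Martin oxidation would give 19.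

Further compounds

F1 | step 8 | [(2R,3R)-3-[3,4,5-tris(benzyloxy)phenyl]oxiran-2-yl]methanol | OC[C@H]1O[C@@H]1c1cc(OCc2ccccc2)c(OCc2ccccc2)c(OCc2ccccc2)c1
F2 | step 8 | (2S,3R)-3-[2,6-bis(benzyloxy)-4-fluorophenyl]-3-[3,4,5-tris(benzyloxy)phenyl]propane-1,2-diol | O[C@H](CO)[C@H](c1cc(OCc2ccccc2)c(OCc2ccccc2)c(OCc2ccccc2)c1)c1c(OCc2ccccc2)cc(F)cc1OCc1ccccc1
F3 | step 8 | (2S,3R)-3-[2,6-bis(benzyloxy)-4-fluorophenyl]-2-hydroxy-3-[3,4,5-tris(benzyloxy)phenyl]propyl 4-methylbenzenesulfonate | O[C@H](COS(=O)(=O)c1ccc(C)cc1)[C@H](c1cc(OCc2ccccc2)c(OCc2ccccc2)c(OCc2ccccc2)c1)c1c(OCc2ccccc2)cc(F)cc1OCc1ccccc1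
F4 | step 8 | (2S)-2-[(R)-[2,6-bis(benzyloxy)-4-fluorophenyl][3,4,5-tris(benzyloxy)phenyl]methyl]oxirane | C1O[C@H]1[C@H](c1cc(OCc2ccccc2)c(OCc2ccccc2)c(OCc2ccccc2)c1)c1c(OCc2ccccc2)cc(F)cc1OCc1ccccc1
F5 | step 8 | [2,4,6-tris(benzyloxy)phenyl]lithium | [Li]c1c(OCc2ccccc2)cc(OCc2ccccc2)cc1OCc1ccccc1
F6 | step 13 | (2R)-3-[2,4-bis(benzyloxy)-6-fluoro-3-[(1R,2R)-2-(methoxymethoxy)-1-[3,4,5-tris(benzyloxy)phenyl]-3-[2,4,6-tris(benzyloxy)phenyl]propyl]phenyl]-2-(methoxymethoxy)-1-[3,4,5-tris(benzyloxy)phenyl]propan-1-ol (both C1 epimers) | COCO[C@H](Cc1c(OCc2ccccc2)cc(OCc2ccccc2)cc1OCc1ccccc1)[C@H](c1cc(OCc2ccccc2)c(OCc2ccccc2)c(OCc2ccccc2)c1)c1c(OCc2ccccc2)c(C[C@@H](OCOC)C(O)c2cc(OCc3ccccc3)c(OCc3ccccc3)c(OCc3ccccc3)c2)c(F)cc1OCc1ccccc1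
F7 | step 13 | (2R)-3-[2,4-bis(benzyloxy)-6-fluoro-3-[(1R,2R)-2-(methoxymethoxy)-1-[3,4,5-tris(benzyloxy)phenyl]-3-[2,4,6-tris(benzyloxy)phenyl]propyl]phenyl]-2-(methoxymethoxy)-1-[3,4,5-tris(benzyloxy)phenyl]propan-1-one | COCO[C@H](Cc1c(OCc2ccccc2)cc(OCc2ccccc2)cc1OCc1ccccc1)[C@H](c1cc(OCc2ccccc2)c(OCc2ccccc2)c(OCc2ccccc2)c1)c1c(OCc2ccccc2)c(C[C@@H](OCOC)C(=O)c2cc(OCc3ccccc3)c(OCc3ccccc3)c(OCc3ccccc3)c2)c(F)cc1OCc1ccccc1
F8 | step 13 | (1R,2R)-3-[2,4-bis(benzyloxy)-6-fluoro-3-[(1R,2R)-2-(methoxymethoxy)-1-[3,4,5-tris(benzyloxy)phenyl]-3-[2,4,6-tris(benzyloxy)phenyl]propyl]phenyl]-2-(methoxymethoxy)-1-[3,4,5-tris(benzyloxy)phenyl]propan-1-ol | COCO[C@H](Cc1c(OCc2ccccc2)cc(OCc2ccccc2)cc1OCc1ccccc1)[C@H](c1cc(OCc2ccccc2)c(OCc2ccccc2)c(OCc2ccccc2)c1)c1c(OCc2ccccc2)c(C[C@@H](OCOC)[C@@H](c2cc(OCc3ccccc3)c(OCc3ccccc3)c(OCc3ccccc3)c2)O)c(F)cc1OCc1ccccc1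
F9 | step 9 | (1R,2R)-1-[2,6-bis(benzyloxy)-3-[(2R)-3-[(tert-butyldimethylsilyl)oxy]-2-hydroxypropyl]-4-fluorophenyl]-1-[3,4,5-tris(benzyloxy)phenyl]-3-[2,4,6-tris(benzyloxy)phenyl]propan-2-ol | O[C@H](Cc1c(OCc2ccccc2)cc(OCc2ccccc2)cc1OCc1ccccc1)[C@H](c1cc(OCc2ccccc2)c(OCc2ccccc2)c(OCc2ccccc2)c1)c1c(OCc2ccccc2)c(C[C@@H](O)CO[Si](C)(C)C(C)(C)C)c(F)cc1OCc1ccccc1
F10 | step 9 | bis(methoxymethyl) ether of F9 | COCO[C@H](Cc1c(OCc2ccccc2)cc(OCc2ccccc2)cc1OCc1ccccc1)[C@H](c1cc(OCc2ccccc2)c(OCc2ccccc2)c(OCc2ccccc2)c1)c1c(OCc2ccccc2)c(C[C@@H](OCOC)CO[Si](C)(C)C(C)(C)C)c(F)cc1OCc1ccccc1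
F11 | step 9 | (2R)-3-[2,4-bis(benzyloxy)-6-fluoro-3-[(1R,2R)-2-(methoxymethoxy)-1-[3,4,5-tris(benzyloxy)phenyl]-3-[2,4,6-tris(benzyloxy)phenyl]propyl]phenyl]-2-(methoxymethoxy)propan-1-ol | COCO[C@H](Cc1c(OCc2ccccc2)cc(OCc2ccccc2)cc1OCc1ccccc1)[C@H](c1cc(OCc2ccccc2)c(OCc2ccccc2)c(OCc2ccccc2)c1)c1c(OCc2ccccc2)c(C[C@@H](OCOC)CO)c(F)cc1OCc1ccccc1
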